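**Plan**
- Retrosynthetic cuts: first the benzylic O1–C2 bond of the chromanone, then the ether bond between the C7 oxygen and the benzylic carbon of the lactone side chain, then the aryl–acyl bond C4a–C4. In the lactone half the cuts are the Wittig-derived C2–C3 bond, the lactone C–O bond and the O4–C3a bond of the tetrahydrofuran.
- Forward order: the tetrahydrofuran (from a sugar) and the γ-lactone are fused in one cascade, the bicycle is joined by ether formation to an acylphloroglucinol that already carries the whole C6–C3 chain, and the chromanone ring is closed last, in the final step.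
- Enabling feature: once the 7-oxygen is alkylated, ring carbon C4a (bearing acyl carbon C4) lies between two equivalent phenolic oxygens (the future O1 and 5-OH), each 1,5 to the benzylic carbon C2. A 6-exo-tet closure by either oxygen gives the same chromanone and the other becomes the chelated 5-OH, so no phenol has to be differentiated.
- Stereochemistry: lactone C5 and C6a are C4 and C2 of D-glucose (used as 3-deoxy-D-erythro-pentose), and C3a follows from the cis ring fusion. The benzylic ether centre is set (R) by Ru-catalysed transfer hydrogenation and inverted to (S) in the etherification. Flavanone C2 comes from ethyl (R)-3-hydroxy-3-phenylpropanoate with inversion in the ring closure.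
- The base-labile 5-hydroxyflavanone is unveiled only in the last operation.

Key step: step 16

Remark: 5-hydroxyflavanones epimerise at C2 under base by reversible ring opening to the chalcone, which is why the pyranone ring is closed at the very end; the descriptors read from the SMILES are 2S (flavanone), S (benzylic ether carbon) and 3aR,5S,6aR (lactone).

**Route**

Step 1
Reactants: 1 1,2:5,6-di-O-isopropylidene-α-D-glucofuranose
Product: 2 3-O-(imidazol-1-ylthiocarbonyl)-1,2:5,6-di-O-isopropylidene-α-D-glucofuranose
Conditions: Im2C=S, ClCH2CH2Cl, reflux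
Reagents that add atoms: 1,1'-thiocarbonyldiimidazole, S=C(n1ccnc1)n1ccnc1
Why: Thiocarbonyl transfer from the diimidazolide acylates the free C3 hydroxyl and gives the radicophilic C=S group required for Barton–McCombie deoxygenation, with no stereocentre touched.

Step 2
Reactants: 2 3-O-(imidazol-1-ylthiocarbonyl)-1,2:5,6-di-O-isopropylidene-α-D-glucofuranose
Product: 3 3-deoxy-1,2:5,6-di-O-isopropylidene-α-D-ribo-hexofuranose
Conditions: Bu3SnH, AIBN (cat.), PhMe, reflux
Reagents that add atoms: none
Why: Barton–McCombie deoxygenation, in which the stannyl radical adds to sulfur, β-scission releases the secondary C3 radical and hydrogen transfer from the stannane leaves a CH2 group, the remaining stereocentres being untouched.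

Step 3
Reactants: 3 3-deoxy-1,2:5,6-di-O-isopropylidene-α-D-ribo-hexofuranose
Product: 5 aldehyde 3-deoxy-1,2-O-isopropylidene-α-D-erythro-pentodialdo-1,4-furanose, via 5,6-diol 4 (not isolated)
Conditions: H5IO6, EtOAc, rt
Reagents that add atoms: none
Why: Periodic acid hydrolyses the more labile terminal acetonide and cleaves the freed 5,6-diol in the same flask (Malaprade glycol cleavage), the cis-fused 1,2-acetonide and the configuration at C4 being retained.

Step 4
Reactants: 5 3-deoxy-1,2-O-isopropylidene-α-D-erythro-pentodialdo-1,4-furanose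
Product: 6 [(3aR,5S,6aR)-2,2-dimethyltetrahydrofuro[2,3-d][1,3]dioxol-5-yl](phenyl)methanol as a mixture of carbinol epimers
Conditions: PhMgBr, THF, −78 to 0 °C; aq. NH4Cl
Reagents that add atoms: phenylmagnesium bromide, Br[Mg]c1ccccc1
Why: Grignard addition to the aldehyde brings in the phenyl ring, and the configuration of the new carbinol is of no consequence because it is erased by oxidation in the next step.

Step 5
Reactants: 6 epimeric carbinols
Product: 7 [(3aR,5S,6aR)-2,2-dimethyltetrahydrofuro[2,3-d][1,3]dioxol-5-yl](phenyl)methanone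
Conditions: DMP, NaHCO3, CH2Cl2, 0 °C to rt
Reagents that add atoms: none
Why: Dess–Martin oxidation under buffered conditions converges both carbinol epimers on one aryl ketone without enolising the α-alkoxy stereocentre.

Step 6
Reactants: 7 aryl ketone
Product: 8 (R)-[(3aR,5S,6aR)-2,2-dimethyltetrahydrofuro[2,3-d][1,3]dioxol-5-yl](phenyl)methanol
Conditions: RuCl(p-cymene)[(S,S)-TsDPEN] (cat.), HCO2H/Et3N (5:2), rt
Reagents that add atoms: none
Why: Noyori asymmetric transfer hydrogenation of an aryl ketone, in which the (S,S)-TsDPEN–Ru hydride adds to the face fixed by the arene CH/π contact, the sense that gives (S)-1-phenylethanol from acetophenone and here, with the α-oxygenated carbon outranking phenyl, the (R)-carbinol under reagent control.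

Step 7
Reactants: 8 (R)-carbinol acetonide
Product: 9 (3R,5S)-5-[(R)-hydroxy(phenyl)methyl]oxolane-2,3-diol (lactol, anomeric mixture)
Conditions: TFA/H2O (9:1), 0 °C to rt
Reagents that add atoms: water, O
Why: Acid-catalysed acetal hydrolysis unmasks the lactol and the 2-hydroxyl, while the benzylic alcohol, deactivated toward ionisation by the adjacent ring oxygen, survives.

Step 8
Reactants: 9 lactol
Product: 12 (3aR,5S,6aR)-5-[(R)-hydroxy(phenyl)methyl]tetrahydrofuro[3,2-b]furan-2(3H)-one, via Z-enoate 10 (not isolated), via butenolide 11 (not isolated)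
Conditions: Ph3P=CHCO2Me, MeOH, rt; then DBU (cat.)
Reagents that add atoms: methyl (triphenylphosphoranylidene)acetate, COC(=O)C=P(c1ccccc1)(c1ccccc1)c1ccccc1
Why: Wittig olefination of the ring-opened lactol in methanol is Z-selective for α-oxygenated aldehydes, the Z-enoate lactonises through its 4-hydroxyl to the butenolide and a 5-exo-trig oxa-Michael addition of the 6-hydroxyl closes the tetrahydrofuran, the new centre C3a being forced to R because only the cis-fused bicycle is attainable while C5 and C6a are carried over from the sugar.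

Step 9
Reactants: 13 ethyl (R)-3-hydroxy-3-phenylpropanoate
Product: 14 (R)-3-hydroxy-N-methoxy-N-methyl-3-phenylpropanamide
Conditions: MeNH(OMe)·HCl, i-PrMgCl, THF, −20 to 0 °C
Reagents that add atoms: N,O-dimethylhydroxylamine hydrochloride, CNOC.Cl
Why: Weinreb amide formation by attack of the chloromagnesium amide of N,O-dimethylhydroxylamine on the ester, the carbinol centre (held as its magnesium alkoxide) not being involved.

Step 10
Reactants: 14 hydroxy Weinreb amide
Product: 15 (R)-3-[(tert-butyldimethylsilyl)oxy]-N-methoxy-N-methyl-3-phenylpropanamide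
Conditions: TBSCl, imidazole, DMF, rt
Reagents that add atoms: tert-butyldimethylsilyl chloride, CC(C)(C)[Si](C)(C)Cl
Why: Standard silylation of the secondary benzylic alcohol masks it as an ether that survives organolithium addition, hydrogenolysis and the first Mitsunobu reaction.

Step 11
Reactants: 16 1,3,5-tris(benzyloxy)benzene
Product: 17 2-bromo-1,3,5-tris(benzyloxy)benzene
Conditions: NBS (1 equiv), DMF, 0 °C
Reagents that add atoms: N-bromosuccinimide, O=C1CCC(=O)N1Br
Why: Electrophilic aromatic bromination of the electron-rich ring, whose three free positions are equivalent, so that a single monobromide results with one equivalent of NBS.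

Step 12
Reactants: 17 2-bromo-1,3,5-tris(benzyloxy)benzene; 15 silyloxy Weinreb amide
Product: 19 (R)-3-[(tert-butyldimethylsilyl)oxy]-3-phenyl-1-[2,4,6-tris(benzyloxy)phenyl]propan-1-one, via aryllithium 18 (not isolated)
Conditions: 17, n-BuLi, THF, −78 °C; then 15, −78 to 0 °C; aq. NH4Cl
Reagents that add atoms: none
Why: Bromine–lithium exchange followed by acyl substitution on the Weinreb amide, whose chelated tetrahedral adduct collapses to the ketone only on work-up, places the acyl carbon between two oxygenated ring carbons and leaves the silyloxy stereocentre untouched.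

Step 13
Reactants: 19 tris(benzyloxy)phenyl ketone
Product: 20 (R)-3-[(tert-butyldimethylsilyl)oxy]-3-phenyl-1-(2,4,6-trihydroxyphenyl)propan-1-one
Conditions: H2 (1 atm), Pd/C, EtOAc, rt
Reagents that add atoms: none
Why: Hydrogenolysis cleaves the three primary benzyl aryl ethers under neutral conditions, under which the vinylogous-acid-like aryl ketone and the hindered benzylic silyl ether are expected to persist.

Step 14
Reactants: 12 lactone alcohol; 20 acylphloroglucinol (in excess)
Product: 21 (3aR,5S,6aR)-5-[(S)-{4-[(R)-3-[(tert-butyldimethylsilyl)oxy]-3-phenylpropanoyl]-3,5-dihydroxyphenoxy}(phenyl)methyl]tetrahydrofuro[3,2-b]furan-2(3H)-one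
Conditions: PPh3, DIAD, THF, 0 °C to rt
Reagents that add atoms: none
Why: Mitsunobu etherification, in which the most acidic, non-chelated hydroxyl of 20 (para to the acyl group) displaces the oxyphosphonium derived from the benzylic alcohol of 12 in an SN2 reaction that inverts (R) to (S), while the two chelated, hindered ortho hydroxyls remain free.

Step 15
Reactants: 21 silyl ether
Product: 22 (3aR,5S,6aR)-5-[(S)-{3,5-dihydroxy-4-[(R)-3-hydroxy-3-phenylpropanoyl]phenoxy}(phenyl)methyl]tetrahydrofuro[3,2-b]furan-2(3H)-one
Conditions: HF·pyridine, THF/pyridine, 0 °C to rt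
Reagents that add atoms: none
Why: Fluoride cleavage of the silyl ether in a buffered acidic medium avoids the E1cB elimination that basic fluoride would trigger in a β-oxy ketone and spares the lactone and the aryl ethers.

Step 16
Reactants: 22 β-hydroxy ketone
Product: 23 (3aR,5S,6aR)-5-[(S)-{[(2S)-5-hydroxy-4-oxo-2-phenyl-3,4-dihydro-2H-chromen-7-yl]oxy}(phenyl)methyl]tetrahydrofuro[3,2-b]furan-2(3H)-one
Conditions: PPh3, DIAD, PhMe/THF (high dilution), 0 °C
Reagents that add atoms: none
Why: The betaine from PPh3 and DIAD deprotonates one of the two equivalent chelating phenols (pKa about 8) and converts the benzylic hydroxyl into an alkoxyphosphonium leaving group, which the phenoxide displaces intramolecularly (Mitsunobu etherification). The closest known reaction type is the intramolecular Mitsunobu cyclisation of 1-(2-hydroxyaryl)-3-hydroxyalkan-1-ones to 2-substituted chroman-4-ones. The pyranone ring closes in 6-exo-tet mode by formation of the O1–C2 bond. The only stereochemical event is SN2 inversion at C2, so the (R)-carbinol inherited from 13 gives the (2S)-flavanone and no other centre is affected. Site selectivity is not required because C4a carries the acyl group between two constitutionally equivalent hydroxyls, either of which gives the same ring while the other ends as the hydrogen-bonded 5-OH; substitution is favoured over E1cB dehydration to the chalcone (which would cyclise without facial control) by the benzylic electrophile held in six-ring reach, by the phenoxide–ketone conjugation that lowers the acidity of the C3 hydrogens, and by low temperature and dilution. As the last step, it leaves the base-labile 5-hydroxyflavanone exposed to no further reagent.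

**Compound list**
1 | 1,2:5,6-di-O-isopropylidene-α-D-glucofuranose | CC1(C)O[C@H]2O[C@H]([C@H]3COC(C)(C)O3)[C@H](O)[C@H]2O1 | starting material
2 | 3-O-(imidazol-1-ylthiocarbonyl)-1,2:5,6-di-O-isopropylidene-α-D-glucofuranose | CC1(C)O[C@H]2O[C@H]([C@H]3COC(C)(C)O3)[C@H](OC(=S)n3ccnc3)[C@H]2O1 | intermediate
3 | 3-deoxy-1,2:5,6-di-O-isopropylidene-α-D-ribo-hexofuranose | CC1(C)O[C@H]2O[C@H]([C@H]3COC(C)(C)O3)C[C@H]2O1 | intermediate
4 | 3-deoxy-1,2-O-isopropylidene-α-D-ribo-hexofuranose (5,6-diol; not isolated) | CC1(C)O[C@H]2O[C@H]([C@H](O)CO)C[C@H]2O1 | intermediate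
5 | 3-deoxy-1,2-O-isopropylidene-α-D-erythro-pentodialdo-1,4-furanose | CC1(C)O[C@H]2O[C@H](C=O)C[C@H]2O1 | intermediate
6 | [(3aR,5S,6aR)-2,2-dimethyltetrahydrofuro[2,3-d][1,3]dioxol-5-yl](phenyl)methanol, both carbinol epimers | CC1(C)O[C@H]2O[C@H](C(O)c3ccccc3)C[C@H]2O1 | intermediate
7 | [(3aR,5S,6aR)-2,2-dimethyltetrahydrofuro[2,3-d][1,3]dioxol-5-yl](phenyl)methanone | CC1(C)O[C@H]2O[C@H](C(=O)c3ccccc3)C[C@H]2O1 | intermediate
8 | (R)-[(3aR,5S,6aR)-2,2-dimethyltetrahydrofuro[2,3-d][1,3]dioxol-5-yl](phenyl)methanol | CC1(C)O[C@H]2O[C@H]([C@H](O)c3ccccc3)C[C@H]2O1 | intermediate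
9 | (3R,5S)-5-[(R)-hydroxy(phenyl)methyl]oxolane-2,3-diol (anomeric mixture) | OC1O[C@H]([C@H](O)c2ccccc2)C[C@H]1O | intermediate
10 | methyl (2Z,4R,6S,7R)-4,6,7-trihydroxy-7-phenylhept-2-enoate (not isolated) | COC(=O)/C=C\[C@H](O)C[C@H](O)[C@H](O)c1ccccc1 | intermediate
11 | (5R)-5-[(2S,3R)-2,3-dihydroxy-3-phenylpropyl]furan-2(5H)-one (not isolated) | O=C1C=C[C@@H](C[C@H](O)[C@H](O)c2ccccc2)O1 | intermediate
12 | (3aR,5S,6aR)-5-[(R)-hydroxy(phenyl)methyl]tetrahydrofuro[3,2-b]furan-2(3H)-one | O=C1C[C@H]2O[C@H]([C@H](O)c3ccccc3)C[C@H]2O1 | intermediate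
13 | ethyl (R)-3-hydroxy-3-phenylpropanoate | CCOC(=O)C[C@@H](O)c1ccccc1 | starting material
14 | (R)-3-hydroxy-N-methoxy-N-methyl-3-phenylpropanamide | CON(C)C(=O)C[C@@H](O)c1ccccc1 | intermediate
15 | (R)-3-[(tert-butyldimethylsilyl)oxy]-N-methoxy-N-methyl-3-phenylpropanamide | CON(C)C(=O)C[C@@H](O[Si](C)(C)C(C)(C)C)c1ccccc1 | intermediate
16 | 1,3,5-tris(benzyloxy)benzene | c1ccc(COc2cc(OCc3ccccc3)cc(OCc3ccccc3)c2)cc1 | starting material
17 | 2-bromo-1,3,5-tris(benzyloxy)benzene | Brc1c(OCc2ccccc2)cc(OCc2ccccc2)cc1OCc1ccccc1 | intermediate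
18 | 2,4,6-tris(benzyloxy)phenyllithium (not isolated) | [Li]c1c(OCc2ccccc2)cc(OCc2ccccc2)cc1OCc1ccccc1 | intermediate
19 | (R)-3-[(tert-butyldimethylsilyl)oxy]-3-phenyl-1-[2,4,6-tris(benzyloxy)phenyl]propan-1-one | O=C(C[C@@H](O[Si](C)(C)C(C)(C)C)c1ccccc1)c1c(OCc2ccccc2)cc(OCc2ccccc2)cc1OCc1ccccc1 | intermediate
20 | (R)-3-[(tert-butyldimethylsilyl)oxy]-3-phenyl-1-(2,4,6-trihydroxyphenyl)propan-1-one | O=C(C[C@@H](O[Si](C)(C)C(C)(C)C)c1ccccc1)c1c(O)cc(O)cc1O | intermediate
21 | (3aR,5S,6aR)-5-[(S)-{4-[(R)-3-[(tert-butyldimethylsilyl)oxy]-3-phenylpropanoyl]-3,5-dihydroxyphenoxy}(phenyl)methyl]tetrahydrofuro[3,2-b]furan-2(3H)-one | O=C1C[C@H]2O[C@H]([C@@H](Oc3cc(O)c(C(=O)C[C@@H](O[Si](C)(C)C(C)(C)C)c4ccccc4)c(O)c3)c3ccccc3)C[C@H]2O1 | intermediate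
22 | (3aR,5S,6aR)-5-[(S)-{3,5-dihydroxy-4-[(R)-3-hydroxy-3-phenylpropanoyl]phenoxy}(phenyl)methyl]tetrahydrofuro[3,2-b]furan-2(3H)-one | O=C1C[C@H]2O[C@H]([C@@H](Oc3cc(O)c(C(=O)C[C@@H](O)c4ccccc4)c(O)c3)c3ccccc3)C[C@H]2O1 | intermediate
23 | (3aR,5S,6aR)-5-[(S)-{[(2S)-5-hydroxy-4-oxo-2-phenyl-3,4-dihydro-2H-chromen-7-yl]oxy}(phenyl)methyl]tetrahydrofuro[3,2-b]furan-2(3H)-one | O=C1C[C@H]2O[C@H]([C@@H](Oc3cc(O)c4c(c3)O[C@H](c3ccccc3)CC4=O)c3ccccc3)C[C@H]2O1 | target

**Totals**
Total step count: 16. Longest linear sequence: 11 steps (steps 1–8, then 14–16, from 1).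

**Steps most likely to fail**

1. Step 16 (ring closure). E1cB loss of the activated β-oxygen would give the chalcone, which recloses without facial control, or the benzylic oxyphosphonium could ionise; either process erodes the configuration at C2. In the fallback the pyranone ring is bought instead of built and C2 is set by catalysis. From 12, Mitsunobu etherification with commercial 5,7-dihydroxychromone (only its 7-OH is free of chelation; PPh3, DIAD, THF) should give 5-hydroxy-7-{(S)-[(3aR,5S,6aR)-2-oxohexahydrofuro[3,2-b]furan-5-yl](phenyl)methoxy}-4H-chromen-4-one F1. Rhodium(I)-catalysed asymmetric 1,4-addition of phenylboronic acid (chiral diene or bisphosphine ligand, enantiomer chosen for 2S; aqueous dioxane) would then return to the route at 23.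

2. Step 14 (ether union). Discrimination between the para and the two ortho hydroxyls of 20 may be insufficient (or the phloroglucinol ring may be C-alkylated), and SN2 at the hindered α-oxygenated benzylic carbon may be slow enough for elimination to compete. In the fallback the order of the two Mitsunobu events is reversed, so that only one reactive phenol is present during the union. From 20, HF·pyridine should give (R)-3-hydroxy-3-phenyl-1-(2,4,6-trihydroxyphenyl)propan-1-one F2; intramolecular Mitsunobu closure at high dilution should give (2S)-pinocembrin F3, whose 5-OH is chelated; Mitsunobu etherification of its 7-OH with 12 returns at 23.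

3. Step 8 (olefination–lactonisation–oxa-Michael cascade). Z-selectivity in the olefination may be poor, so that the E-enoate closes to C-glycoside esters of which only the cis isomer can lactonise, or the benzylic hydroxyl may compete in a six-membered oxa-Michael closure. The fallback replaces the Wittig reagent by a doubly activated carbon acid. From 9, Knoevenagel condensation with Meldrum's acid (Et3N, DMF, 40 °C) and oxa-Michael closure should give 5-{(2R,3R,5S)-3-hydroxy-5-[(R)-hydroxy(phenyl)methyl]oxolan-2-yl}-2,2-dimethyl-1,3-dioxane-4,6-dione F4. Its cis 3-hydroxyl opens the dioxanedione to (3aR,5S,6aR)-5-[(R)-hydroxy(phenyl)methyl]-2-oxohexahydrofuro[3,2-b]furan-3-carboxylic acid F5, which decarboxylates in the same flask and returns at 12.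

**Further compounds**
F1 | step 16 | 5-hydroxy-7-{(S)-[(3aR,5S,6aR)-2-oxohexahydrofuro[3,2-b]furan-5-yl](phenyl)methoxy}-4H-chromen-4-one | O=C1C[C@H]2O[C@H]([C@@H](Oc3cc(O)c4c(c3)OC=CC4=O)c3ccccc3)C[C@H]2O1
F2 | step 14 | (R)-3-hydroxy-3-phenyl-1-(2,4,6-trihydroxyphenyl)propan-1-one | O=C(C[C@@H](O)c1ccccc1)c1c(O)cc(O)cc1O
F3 | step 14 | (2S)-pinocembrin, (2S)-5,7-dihydroxy-2-phenylchroman-4-one | Oc1cc(O)c2c(c1)O[C@H](c1ccccc1)CC2=O
F4 | step 8 | 5-{(2R,3R,5S)-3-hydroxy-5-[(R)-hydroxy(phenyl)methyl]oxolan-2-yl}-2,2-dimethyl-1,3-dioxane-4,6-dione | CC1(C)OC(=O)C(C(=O)O1)[C@H]1O[C@H]([C@H](O)c2ccccc2)C[C@H]1O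
F5 | step 8 | (3aR,5S,6aR)-5-[(R)-hydroxy(phenyl)methyl]-2-oxohexahydrofuro[3,2-b]furan-3-carboxylic acid | O=C1C(C(=O)O)[C@H]2O[C@H]([C@H](O)c3ccccc3)C[C@H]2O1
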